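Of the constants I could read from the runs, I first asked how far an error in each would move the answers.

| setting | birch | elm | larch | autumn | summer | winter |
|---|---|---|---|---|---|---|
| starting material | 0.87 M | 0.58 M | 1.3 M | 0.87 M | 0.87 M | 0.87 M |
| remark | run made earlier | run made earlier | run made earlier | everything together in a closed stirred flask, run for 10 min | one stirred flow tank at steady state, fed with the mixture as stated, mean residence time 10 min | a tube with plug flow, the mixed feed as stated, residence time 10 min |
| time |  |  |  | 10 min |  | 10 min |

| run | time / min | target / % |
|---|---|---|
| birch | 0.500 | 1 |
| birch | 1.00 | 2 |
| birch | 2.50 | 3 |
| birch | 6.00 | 11 |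
| elm | 3.00 | 8 |
| elm | 6.00 | 11 |
| elm | 10.0 | 13 |
| elm | 12.0 | 22 |
| larch | 3.00 | 8 |
| larch | 6.00 | 11 |
| larch | 10.0 | 21 |
| larch | 12.0 | 19 |

(readings scatter by 2 percentage points)

- the stated concentrations are those of everything mixed, before any reaction; amounts are the same in each set-up
- the earlier runs were read with a standard deviation of 2 percentage points
- the earlier runs were made in a closed, stirred flask

1. the set-up with the highest amount of target at the outlet or at the end, in percent of the starting material put in ("none" if the first two lie within 2 percentage points) (autumn / summer / winter / none)
2. amount of target at the outlet or at the end, in percent of the starting material put in, autumn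
3. amount of target at the outlet or at the end, in percent of the starting material put in, summer
4. amount of target at the outlet or at the end, in percent of the starting material put in, winter

The charge could stay rough: at 6.00 min the elm and larch runs both read 11% of their charge, though larch started at about twice the concentration of elm. So I took the rate as first order, with the fraction formed independent of the charge. The constant that counted was the yield constant, the fraction of the unconverted charge that reaches target per minute, which I read as 0.0191 min⁻¹ from the mean of the two readings at 12.0 min. Those readings taken singly gave 0.0176 min⁻¹ and 0.0207 min⁻¹, which moved my estimate for the closed flask from 16.1% to 18.7%. Even at the higher value, my estimate put the closed flask ahead of the tank by 1.5 percentage points, less than the margin of 2 points. With 0.0191 min⁻¹, my reckoning gave 17.4% for autumn and for winter, whose plug flow gives each portion the same time, and 16.0% for summer.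

The forecast stood a little higher: 18% for autumn, 18% for winter, 16.7% for summer, and best none: “The flask and tube tie for the highest, so best is none.”

The simulation gave 18.6% for autumn, 18.6% for winter and 16.6% for summer, and best none.

    intermediate C → target (k = 0.00290 s⁻¹)
    target ⇌ isomer of the product (K = 0.230, k = 0.00710 s⁻¹)
    intermediate B ⇌ intermediate D (K = 0.440, k = 0.0310 s⁻¹)
    starting material ⇌ intermediate B (K = 1.00, k = 0.0730 s⁻¹)
    starting material → intermediate A (k = 0.400 s⁻¹)
    intermediate A ⇌ intermediate C (K = 0.190, k = 0.00920 s⁻¹)

The autumn flask had not come to rest at 10 min: besides its 18.6% of target, it still held 65.5% as intermediate A and 11.9% as intermediate C. Carried to ten times the time, 0.0191 min⁻¹ gives 85.2% of target, while that longer autumn flask gives 75.6%, which is less. Even so, the extra time still adds 57 points of target.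

The data come from a simulation for an exercise, and the scatter is random.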